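**Plan**
- Retrosynthesis cuts C8–O and C9–C10 (ring B) and returns the C4–C5 bond to a C4–C10 bond, so ring A becomes a 1,2,2-trimethylcyclopentane with C5 as an exocyclic, sulfonate-bearing carbon. It then cuts C6–C7 (enolate alkylation) and the methyl bonds at C4 and C10 (cuprate addition, methylation).
- Enabling feature: in ring A (C1–C5, C10) the CH carbon C5 lies between two quaternary carbons, C4 (CMe2) and C10 (C–Me). A cation at C5 beside C10 in a five-membered ring is relieved by a 1,2-shift of C4, which makes six-membered ring A and puts the charge on C10, within reach of alkene carbon C9.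
- Forward: the C7–C9/C11–C15 chain with the E C8=C9 alkene comes from (S)-citronellol; the cyclopentyl methyl ketone from 1-acetyl-2-methylcyclopentene (Me2CuLi, then MeI); enolate alkylation joins them at C6–C7; CBS reduction and mesylation arm C5.
- Rings: ring A arises first by 5→6 ring expansion, ring B directly after by cation–olefin closure C9–C10, and water ends the cascade at C8, all in the last step.
- Stereochemistry: C13 from (S)-citronellol; C5 from the CBS-set carbinol (inversion in the shift); C10, C9 and C8 from chair closure onto the E-alkene and anti capture by water.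

Key step: step 8

Remark: the quaternary ring carbon of the cyclopentyl methyl ketone is carried as the racemate, because it becomes the planar C10 cation in the last step. The coupled ketone, its alcohol and its mesylate are therefore each a pair of epimers at that carbon (left undefined in their SMILES) that converge on one cation.

Step 1
Reactants: 1 (S)-(−)-citronellol, (3S)-3,7-dimethyloct-6-en-1-ol
Product: 2 (3S)-3,7-dimethyloct-6-en-1-yl acetate
Conditions: Ac2O, pyridine, 4-(dimethylamino)pyridine (cat.), CH2Cl2, 0 → 23 °C
Reagents that add atoms: acetic anhydride, CC(=O)OC(C)=O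
Why: DMAP-catalysed acylation of the primary alcohol installs the acetate of the target at the outset and does not touch the chiral-pool centre (future C13).

Step 2
Reactants: 2 (3S)-3,7-dimethyloct-6-en-1-yl acetate
Product: 3 (3S,6E)-8-hydroxy-3,7-dimethyloct-6-en-1-yl acetate
Conditions: SeO2 (0.3 equiv), t-BuOOH (2 equiv), salicylic acid (0.1 equiv), CH2Cl2, 23 °C
Reagents that add atoms: selenium dioxide, O=[Se]=O (delivers the oxygen); tert-butyl hydroperoxide, CC(C)(C)OO (restores SeO2, net oxygen source)
Why: the SeO2-catalysed allylic oxidation (ene reaction, then 2,3-sigmatropic shift) attacks the E-methyl group of the trisubstituted alkene, so the hydroxyl ends on the carbon trans to the chain (future C7) with the E geometry that later fixes C9.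

Step 3
Reactants: 3 (3S,6E)-8-hydroxy-3,7-dimethyloct-6-en-1-yl acetate
Product: 4 (3S,6E)-8-bromo-3,7-dimethyloct-6-en-1-yl acetate
Conditions: CBr4, PPh3, CH2Cl2, 0 °C
Reagents that add atoms: carbon tetrabromide, BrC(Br)(Br)Br
Why: the Appel reaction converts the primary allylic alcohol into the bromide by SN2 displacement of the oxyphosphonium ion, without allylic transposition or loss of the E geometry.

Step 4
Reactants: 5 1-(2-methylcyclopent-1-en-1-yl)ethan-1-one (1-acetyl-2-methylcyclopentene)
Product: 7 1-(1,2,2-trimethylcyclopentyl)ethan-1-one (racemic), via lithium cyclopentylidene enolate 6 (not isolated)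
Conditions: Me2CuLi (from CuI and 2 MeLi), Et2O, 0 °C; then MeI (excess), DMPU, 0 → 23 °C
Reagents that add atoms: lithium dimethylcuprate, [Li+].C[Cu-]C; iodomethane, CI
Why: cuprate conjugate addition to the β-methyl enone creates the CMe2 carbon (future C4) and a regiodefined enolate, whose C-methylation (conjugate addition–enolate alkylation) builds the adjacent quaternary carbon (future C10), racemic but planar in the key step.

Step 5
Reactants: 7 1-(1,2,2-trimethylcyclopentyl)ethan-1-one; 4 (3S,6E)-8-bromo-3,7-dimethyloct-6-en-1-yl acetate
Product: 9 (3S,6E)-3,7-dimethyl-10-oxo-10-(1,2,2-trimethylcyclopentyl)dec-6-en-1-yl acetate (pair of epimers at the ring quaternary carbon), via lithium methyl-ketone enolate 8 (not isolated)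
Conditions: LiN(iPr)2 (1.05 equiv), THF, −78 °C; then 4 (0.9 equiv), DMPU, −78 → −30 °C
Reagents that add atoms: none
Why: the ketone can enolise only toward its methyl group, so a single lithium enolate displaces the primary allylic bromide by SN2 (enolate alkylation) at low temperature, faster than it attacks the acetate, and joins C6 to C7.

Step 6
Reactants: 9 (3S,6E)-3,7-dimethyl-10-oxo-10-(1,2,2-trimethylcyclopentyl)dec-6-en-1-yl acetate
Product: 10 (3S,6E,10S)-10-hydroxy-3,7-dimethyl-10-(1,2,2-trimethylcyclopentyl)dec-6-en-1-yl acetate
Conditions: (R)-Me-CBS oxazaborolidine [(3aR)-1-methyl-3,3-diphenyltetrahydro-1H,3H-pyrrolo[1,2-c][1,3,2]oxazaborole] (0.2 equiv), catecholborane (1.5 equiv), toluene, −78 → −30 °C; then MeOH, aq. NaHCO3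
Reagents that add atoms: none
Why: CBS reduction with catecholborane, which neither hydroborates the alkene nor reduces the acetate, delivers hydride under catalyst control between the large tert-alkyl and the small primary alkyl group and sets the (S)-carbinol (future C5) for both epimers of the ring centre.

Step 7
Reactants: 10 (3S,6E,10S)-10-hydroxy-3,7-dimethyl-10-(1,2,2-trimethylcyclopentyl)dec-6-en-1-yl acetate
Product: 11 (3S,6E,10S)-3,7-dimethyl-10-[(methylsulfonyl)oxy]-10-(1,2,2-trimethylcyclopentyl)dec-6-en-1-yl acetate
Conditions: MsCl, Et3N, CH2Cl2, −10 °C; used without purification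
Reagents that add atoms: methanesulfonyl chloride, CS(=O)(=O)Cl
Why: sulfonylation (mesylation via sulfene) turns the hindered neopentylic alcohol into a leaving group with retention at carbon.

Step 8
Reactants: 11 (3S,6E,10S)-3,7-dimethyl-10-[(methylsulfonyl)oxy]-10-(1,2,2-trimethylcyclopentyl)dec-6-en-1-yl acetate
Product: 14 (13S)-8α-hydroxylabdan-15-yl acetate, (3S)-5-[(1R,2R,4aS,8aS)-2-hydroxy-2,5,5,8a-tetramethyldecahydronaphthalen-1-yl]-3-methylpentyl acetate (target), via ring-expanded cyclohexyl C10 cation 12 (not isolated), via labdan-8-yl cation 13 (not isolated)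
Conditions: 1,1,1,3,3,3-hexafluoropropan-2-ol (0.02 M), H2O (10 equiv), 2,6-di-tert-butylpyridine (2 equiv), 0 → 40 °C
Reagents that add atoms: water, O
Why: Proposed new method: in the ionising, non-nucleophilic solvent the C5–OMs bond breaks with antiperiplanar 1,2-shift of the ring CMe2 carbon (C4) from the quaternary ring carbon (C10) to C5, which turns the cyclopentane into the cyclohexane of ring A and leaves a tertiary cation at C10; C9 of the trisubstituted alkene attacks this cation to close ring B, and the tertiary C8 cation so formed is hydrated while the hindered pyridine takes up the methanesulfonic acid. The closest known reaction types are the solvolytic Wagner–Meerwein ring expansion of cyclopentylcarbinyl sulfonates and the acid-mediated cyclisation of monocyclic homofarnesyl-type cations to trans-decalins, which have not been run as one cascade started by a ring shift. Ring A is not closed but enlarged from five to six atoms by the C4 shift, and ring B closes in 6-endo-trig mode (C9 onto C10) through a chair transition state. C5 is fixed by the carbinol centre of 11 through inversion in the concerted shift, C10 by equatorial attack of the chain held on C5 (trans ring fusion, chair–chair), C9 by the E geometry of the alkene (C11 equatorial) and C8 by anti addition across that alkene, so that water enters equatorially on the α face. The step needs migration of the CMe2 carbon in preference to the ring CH2 and the methyl group, which the higher migratory aptitude of the more substituted carbon and the relief of strain between the two adjacent quaternary centres should secure, and it needs cyclisation and hydration to outrun proton loss, which the alkene placed for six-membered closure and a medium with water as the only nucleophile and no effective base for the cations should secure.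

**Compound list**
1 | (S)-(−)-citronellol, (3S)-3,7-dimethyloct-6-en-1-ol | OCC[C@@H](C)CCC=C(C)C | starting material
2 | (3S)-3,7-dimethyloct-6-en-1-yl acetate | CC(=O)OCC[C@@H](C)CCC=C(C)C | intermediate
3 | (3S,6E)-8-hydroxy-3,7-dimethyloct-6-en-1-yl acetate | CC(=O)OCC[C@@H](C)CC/C=C(\C)CO | intermediate
4 | (3S,6E)-8-bromo-3,7-dimethyloct-6-en-1-yl acetate | CC(=O)OCC[C@@H](C)CC/C=C(\C)CBr | intermediate
5 | 1-(2-methylcyclopent-1-en-1-yl)ethan-1-one | CC(=O)C1=C(C)CCC1 | starting material
6 | lithium 1-(2,2-dimethylcyclopentylidene)ethan-1-olate (not isolated) | [Li+].CC([O-])=C1CCCC1(C)C | intermediate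
7 | 1-(1,2,2-trimethylcyclopentyl)ethan-1-one (racemic) | CC(=O)C1(C)CCCC1(C)C | intermediate
8 | lithium 1-(1,2,2-trimethylcyclopentyl)ethen-1-olate (not isolated) | [Li+].C=C([O-])C1(C)CCCC1(C)C | intermediate
9 | (3S,6E)-3,7-dimethyl-10-oxo-10-(1,2,2-trimethylcyclopentyl)dec-6-en-1-yl acetate (epimers at the ring quaternary carbon) | CC(=O)OCC[C@@H](C)CC/C=C(\C)CCC(=O)C1(C)CCCC1(C)C | intermediate
10 | (3S,6E,10S)-10-hydroxy-3,7-dimethyl-10-(1,2,2-trimethylcyclopentyl)dec-6-en-1-yl acetate (epimers at the ring quaternary carbon) | CC(=O)OCC[C@@H](C)CC/C=C(\C)CC[C@H](O)C1(C)CCCC1(C)C | intermediate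
11 | (3S,6E,10S)-3,7-dimethyl-10-[(methylsulfonyl)oxy]-10-(1,2,2-trimethylcyclopentyl)dec-6-en-1-yl acetate (epimers at the ring quaternary carbon) | CC(=O)OCC[C@@H](C)CC/C=C(\C)CC[C@H](OS(C)(=O)=O)C1(C)CCCC1(C)C | intermediate
12 | 2-[(3E,7S)-9-acetoxy-3,7-dimethylnon-3-en-1-yl]-1,3,3-trimethylcyclohexan-1-ylium, ring carbon 2 (C5) configured as in 14 (not isolated) | CC(=O)OCC[C@@H](C)CC/C=C(\C)CC[C@@H]1[C+](C)CCCC1(C)C | intermediate
13 | (13S)-15-acetoxylabdan-8-ylium (not isolated) | CC(=O)OCC[C@@H](C)CC[C@@H]1[C@@]2(C)CCCC(C)(C)[C@@H]2CC[C+]1C | intermediate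
14 | (13S)-8α-hydroxylabdan-15-yl acetate, (5S,8R,9R,10S,13S) | CC(=O)OCC[C@@H](C)CC[C@@H]1[C@@]2(C)CCCC(C)(C)[C@@H]2CC[C@@]1(C)O | target

**Step count and risks**
Total step count: 8. Longest linear sequence: 7 (steps 1, 2, 3, 5, 6, 7, 8 from (S)-citronellol); step 4 is the one-step side branch.

Steps most likely to fail:

1. Step 8. The ring CH2 or the methyl group may migrate instead of the CMe2 carbon. A proton may be lost from the C10 or the C8 cation before cyclisation or hydration. Ring B may close to the cis ring fusion. The fallback sets out from 11 and comes back at 14, with the two events separated and each run as a known reaction. Solvolysis of 11 in a water-rich medium (acetone–H2O 1:1, CaCO3, 50 °C) hydrates the ring-expanded C10 cation before it can cyclise and should give (3S,6E)-9-[(1S)-2-hydroxy-2,6,6-trimethylcyclohexyl]-3,7-dimethylnon-6-en-1-yl acetate F1 (both C10 epimers). Cyclisation under the superacid conditions known for monocyclic terpenoid precursors (ClSO3H, 2-nitropropane, −78 °C, Et3N quench) should give mainly (13S)-labd-7-en-15-yl acetate F2. Epoxidation with mCPBA (NaHCO3, CH2Cl2, 0 °C) from the α face, away from the axial C10 methyl group, should give (13S)-7α,8α-epoxylabdan-15-yl acetate F3. LiAlH4 (THF, reflux) opens the epoxide at C7 and removes the acetate to give (13S)-labdane-8α,15-diol F4. Ac2O in pyridine at 0 °C acetylates only the primary hydroxyl and returns to 14.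

2. Step 4. Conjugate addition to the fully substituted enone may stall, and the hindered enolate may undergo O-methylation or proton exchange toward the methyl ketone side. The fallback sets out from 5 and comes back at 7, with the methyl group on the quaternary carbon brought in as a cyclopropane carbon instead of by enolate alkylation. Me2CuLi with Me3SiCl (Et2O, −78 → 0 °C) traps the conjugate adduct as trimethyl{[1-(2,2-dimethylcyclopentylidene)ethyl]oxy}silane F5. Simmons–Smith cyclopropanation (Et2Zn, CH2I2, CH2Cl2) gives trimethyl[(1,4,4-trimethylspiro[2.4]heptan-1-yl)oxy]silane F6. NaOH in aqueous MeOH at reflux opens the cyclopropanol at the bond between the carbinol carbon and the CH2 group and gives 7.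

3. Step 5. Acyl transfer from the acetate to the enolate, or enolate equilibration with double alkylation, may compete. The fallback sets out from 3 and 7 and comes back at 9, with the C6–C7 bond made under neutral conditions by a Tsuji–Trost-type allylation. ClCO2Me and pyridine convert 3 into (3S,6E)-8-[(methoxycarbonyl)oxy]-3,7-dimethyloct-6-en-1-yl acetate F7. LiN(iPr)2 then Me3SiCl (THF, −78 °C) convert 7 into trimethyl{[1-(1,2,2-trimethylcyclopentyl)ethenyl]oxy}silane F8. F7 and F8 with Pd2(dba)3·CHCl3 and 1,2-bis(diphenylphosphino)ethane (zerovalent palladium, THF, reflux) should give 9 by attack of the enol ether at the unsubstituted end of the π-allyl complex.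

Further compounds
F1 | step 8 | (3S,6E)-9-[(1S)-2-hydroxy-2,6,6-trimethylcyclohexyl]-3,7-dimethylnon-6-en-1-yl acetate (epimers at the carbinol carbon) | CC(=O)OCC[C@@H](C)CC/C=C(\C)CC[C@@H]1C(C)(O)CCCC1(C)C
F2 | step 8 | (13S)-labd-7-en-15-yl acetate | CC(=O)OCC[C@@H](C)CC[C@@H]1[C@@]2(C)CCCC(C)(C)[C@@H]2CC=C1C
F3 | step 8 | (13S)-7α,8α-epoxylabdan-15-yl acetate | CC(=O)OCC[C@@H](C)CC[C@@H]1[C@@]2(C)CCCC(C)(C)[C@@H]2C[C@H]3O[C@]31C
F4 | step 8 | (13S)-labdane-8α,15-diol | OCC[C@@H](C)CC[C@@H]1[C@@]2(C)CCCC(C)(C)[C@@H]2CC[C@@]1(C)O
F5 | step 4 | trimethyl{[1-(2,2-dimethylcyclopentylidene)ethyl]oxy}silane | CC(O[Si](C)(C)C)=C1CCCC1(C)C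
F6 | step 4 | trimethyl[(1,4,4-trimethylspiro[2.4]heptan-1-yl)oxy]silane | CC1(O[Si](C)(C)C)CC12CCCC2(C)C
F7 | step 5 | (3S,6E)-8-[(methoxycarbonyl)oxy]-3,7-dimethyloct-6-en-1-yl acetate | CC(=O)OCC[C@@H](C)CC/C=C(\C)COC(=O)OC
F8 | step 5 | trimethyl{[1-(1,2,2-trimethylcyclopentyl)ethenyl]oxy}silane | C=C(O[Si](C)(C)C)C1(C)CCCC1(C)C
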